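Ring C of the flavanone half is disconnected at C4–C3 and O1–C2. This leaves a ring A salicylaldehyde and a two-carbon arylacetylene that already carries the luteolin unit through the hindered C2'–C8'' biaryl bond, made by Suzuki coupling. The key step joins them in one flask: rhodium-catalysed addition of the aldehyde C–H across the terminal alkyne forms C4–C3 as a 2'-hydroxychalcone, and oxa-Michael addition of the phenol forms O1–C2. It exploits the ortho pair of phenol oxygen O1 and acyl carbon C4 on ring A, which directs the C–H activation and then closes ring C. The racemic flavanone is resolved by asymmetric transfer hydrogenation before global hydrogenolysis.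

Key step: step 8

Remark: the structure leaves the sense of the hindered biaryl axis (C2' of ring B to C8 of the luteolin unit) undefined; the route controls C2 only and takes the axis as it forms (a rotamer mixture if rotation is slow).

Step 1
Reactants: 1 luteolin
Product: 2 5,7-bis(benzyloxy)-2-[3,4-bis(benzyloxy)phenyl]-4H-chromen-4-one (tetra-O-benzylluteolin)
Conditions: BnBr (6 equiv), K2CO3, KI (cat.), DMF, 80 °C
Reagents that add atoms: benzyl bromide, BrCc1ccccc1
Why: Williamson etherification, in which excess reagent and heat should also alkylate the hydrogen-bonded 5-hydroxyl.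

Step 2
Reactants: 2 tetra-O-benzylluteolin
Product: 3 5,7-bis(benzyloxy)-2-[3,4-bis(benzyloxy)phenyl]-8-iodo-4H-chromen-4-one
Conditions: N-iodosuccinimide, CF3CO2H (cat.), MeCN/CH2Cl2, 0 °C to rt
Reagents that add atoms: N-iodosuccinimide, O=C1CCC(=O)N1I
Why: Electrophilic aromatic iodination, expected at C8 of the 5,7-dialkoxy ring A because C6 lies between two benzyloxy groups and ring B is deactivated by the chromone.

Step 3
Reactants: 4 2-bromo-3-hydroxy-4-methoxybenzaldehyde (2-bromoisovanillin)
Product: 5 2-bromo-3,4-dihydroxybenzaldehyde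
Conditions: BBr3, CH2Cl2, −78 °C to 0 °C; then H2O
Reagents that add atoms: none
Why: Lewis acid cleavage of the aryl methyl ether (bromide removes the methyl group from the boron-complexed ether), which should leave the aldehyde and the aryl bromide untouched at low temperature.

Step 4
Reactants: 5 2-bromo-3,4-dihydroxybenzaldehyde
Product: 6 3,4-bis(benzyloxy)-2-bromobenzaldehyde
Conditions: BnBr, K2CO3, DMF, 60 °C
Reagents that add atoms: benzyl bromide, BrCc1ccccc1
Why: Williamson etherification of both catechol hydroxyls.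

Step 5
Reactants: 3 8-iodo-tetra-O-benzylluteolin; 6 3,4-bis(benzyloxy)-2-bromobenzaldehyde
Product: 8 biaryl aldehyde (C8 of tetra-O-benzylluteolin bonded to C2 of 3,4-bis(benzyloxy)benzaldehyde), via flavone 8-boronic pinacol ester 7 (not isolated)
Conditions: PdCl2(MeCN)2 (5 mol%), SPhos (10 mol%), pinacolborane, Et3N, 1,4-dioxane, 80 °C; then 6, K3PO4, H2O, 100 °C
Reagents that add atoms: none
Why: Miyaura-type borylation of the aryl iodide followed by Suzuki–Miyaura coupling in the same flask, where the dialkylbiarylphosphine should support oxidative addition into the ortho-formyl bromide and the slow transmetalation and reductive elimination of a tetra-ortho-substituted biaryl.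

Step 6
Reactants: 8 biaryl aldehyde
Product: 9 5,7-bis(benzyloxy)-2-[3,4-bis(benzyloxy)phenyl]-8-[2,3-bis(benzyloxy)-6-ethynylphenyl]-4H-chromen-4-one (biaryl alkyne)
Conditions: dimethyl (1-diazo-2-oxopropyl)phosphonate, K2CO3, MeOH/THF, rt
Reagents that add atoms: dimethyl (1-diazo-2-oxopropyl)phosphonate, COP(=O)(OC)C(=[N+]=[N-])C(C)=O
Why: Ohira–Bestmann (Seyferth–Gilbert) homologation, in which the diazomethylphosphonate anion formed in situ olefinates the aldehyde and the alkylidene carbene rearranges to the terminal alkyne under conditions mild enough for the flavone.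

Step 7
Reactants: 10 2,4,6-trihydroxybenzaldehyde
Product: 11 4,6-bis(benzyloxy)-2-hydroxybenzaldehyde
Conditions: BnBr (2.0 equiv), K2CO3, DMF, 0 °C to rt
Reagents that add atoms: benzyl bromide, BrCc1ccccc1
Why: Williamson etherification that should stop after two alkylations, since the last hydroxyl is hydrogen-bonded to the formyl group and the least reactive.

Step 8
Reactants: 9 biaryl alkyne; 11 4,6-bis(benzyloxy)-2-hydroxybenzaldehyde
Product: 13 racemic octabenzyl flavanone–flavone (5,7-bis(benzyloxy)flavanone whose ring B carries 3',4'-bis(benzyloxy) groups and, at C2', the C8 of tetra-O-benzylluteolin), via (E)-2'-hydroxychalcone 12 (not isolated)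
Conditions: [RhCl(cod)]2 (5 mol%), dppf (10 mol%), Na2CO3 (10 mol%), toluene, 90 °C; then CsF, 90 °C
Reagents that add atoms: none
Why: The rhodium phenoxide of 11 adds oxidatively into the aldehyde C–H, the acyl rhodium hydride inserts the terminal alkyne of 9 with rhodium at the unhindered terminal carbon, and reductive elimination forms C3–C4 as the (E)-2'-hydroxychalcone 12; fluoride then frees the phenoxide, which adds to the enone β-carbon and forms O1–C2. The closest known reaction type is the tandem rhodium-catalysed alkyne hydroacylation/oxa-Michael addition of salicylaldehydes to chroman-4-ones. Ring C closes in the 6-endo-trig mode. C2 is formed here without control, as both enantiomers, and is resolved in step 9. The step needs linear regioselectivity, which the terminal alkyne and its ortho-biaryl bulk should secure, and chemoselectivity for the chelating salicylaldehyde C–H, which the non-chelating flavone and the benzyl ethers cannot rival. The free 2-hydroxyl of 11 serves first as directing group and then as ring-closing nucleophile, and the benzyl group on the other ortho oxygen should keep the chalcone from closing before the C–C bond formation is complete.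

Step 9
Reactants: 13 racemic octabenzyl flavanone–flavone
Product: 14 (2S)-octabenzyl flavanone–flavone
Conditions: RuCl[(R,R)-TsDPEN](p-cymene) (5 mol%), HCO2H/Et3N (5:2), EtOAc, 40 °C, stopped past half conversion
Reagents that add atoms: none
Why: Kinetic resolution by Noyori-type asymmetric transfer hydrogenation, a known way to resolve flavanones, in which the (R,R)-catalyst should reduce the (2R)-ketone to the cis-(2R,4R)-alcohol much faster than the (2S)-ketone, so that C2 of recovered 14 is S by selection while the vinylogous-ester carbonyl of the flavone is not reduced.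

Step 10
Reactants: 14 (2S)-octabenzyl flavanone–flavone
Product: 15 target, (2S)-eriodictyol-(2'→8'')-luteolin
Conditions: H2 (1 atm), Pd(OH)2/C, THF/MeOH, rt, stopped when debenzylation is complete
Reagents that add atoms: none
Why: Hydrogenolysis of the eight benzyl ethers under neutral conditions, which should neither open nor epimerise the flavanone (no base, no strong acid) and should leave the flavone double bond in place.

Compound list
1 | luteolin | O=c1cc(-c2ccc(O)c(O)c2)oc2cc(O)cc(O)c12 | starting material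
2 | 5,7-bis(benzyloxy)-2-[3,4-bis(benzyloxy)phenyl]-4H-chromen-4-one | O=c1cc(-c2ccc(OCc3ccccc3)c(OCc3ccccc3)c2)oc2cc(OCc3ccccc3)cc(OCc3ccccc3)c12 | intermediate
3 | 5,7-bis(benzyloxy)-2-[3,4-bis(benzyloxy)phenyl]-8-iodo-4H-chromen-4-one | O=c1cc(-c2ccc(OCc3ccccc3)c(OCc3ccccc3)c2)oc2c(I)c(OCc3ccccc3)cc(OCc3ccccc3)c12 | intermediate
4 | 2-bromo-3-hydroxy-4-methoxybenzaldehyde | O=Cc1ccc(OC)c(O)c1Br | starting material
5 | 2-bromo-3,4-dihydroxybenzaldehyde | O=Cc1ccc(O)c(O)c1Br | intermediate
6 | 3,4-bis(benzyloxy)-2-bromobenzaldehyde | O=Cc1ccc(OCc2ccccc2)c(OCc2ccccc2)c1Br | intermediate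
7 | 5,7-bis(benzyloxy)-2-[3,4-bis(benzyloxy)phenyl]-8-(4,4,5,5-tetramethyl-1,3,2-dioxaborolan-2-yl)-4H-chromen-4-one | O=c1cc(-c2ccc(OCc3ccccc3)c(OCc3ccccc3)c2)oc2c(B3OC(C)(C)C(C)(C)O3)c(OCc3ccccc3)cc(OCc3ccccc3)c12 | intermediate (not isolated)
8 | 2-{5,7-bis(benzyloxy)-2-[3,4-bis(benzyloxy)phenyl]-4-oxo-4H-chromen-8-yl}-3,4-bis(benzyloxy)benzaldehyde | O=Cc1ccc(OCc2ccccc2)c(OCc2ccccc2)c1-c1c(OCc2ccccc2)cc(OCc2ccccc2)c2c(=O)cc(-c3ccc(OCc4ccccc4)c(OCc4ccccc4)c3)oc12 | intermediate
9 | 5,7-bis(benzyloxy)-2-[3,4-bis(benzyloxy)phenyl]-8-[2,3-bis(benzyloxy)-6-ethynylphenyl]-4H-chromen-4-one | C#Cc1ccc(OCc2ccccc2)c(OCc2ccccc2)c1-c1c(OCc2ccccc2)cc(OCc2ccccc2)c2c(=O)cc(-c3ccc(OCc4ccccc4)c(OCc4ccccc4)c3)oc12 | intermediate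
10 | 2,4,6-trihydroxybenzaldehyde | O=Cc1c(O)cc(O)cc1O | starting material
11 | 4,6-bis(benzyloxy)-2-hydroxybenzaldehyde | O=Cc1c(O)cc(OCc2ccccc2)cc1OCc1ccccc1 | intermediate
12 | (E)-1-[4,6-bis(benzyloxy)-2-hydroxyphenyl]-3-{3,4-bis(benzyloxy)-2-[5,7-bis(benzyloxy)-2-(3,4-bis(benzyloxy)phenyl)-4-oxo-4H-chromen-8-yl]phenyl}prop-2-en-1-one | O=C(/C=C/c1ccc(OCc2ccccc2)c(OCc2ccccc2)c1-c1c(OCc2ccccc2)cc(OCc2ccccc2)c2c(=O)cc(-c3ccc(OCc4ccccc4)c(OCc4ccccc4)c3)oc12)c1c(O)cc(OCc2ccccc2)cc1OCc1ccccc1 | intermediate (not isolated)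
13 | racemic 5,7-bis(benzyloxy)-2-{3,4-bis(benzyloxy)-2-[5,7-bis(benzyloxy)-2-(3,4-bis(benzyloxy)phenyl)-4-oxo-4H-chromen-8-yl]phenyl}chroman-4-one | O=C1CC(c2ccc(OCc3ccccc3)c(OCc3ccccc3)c2-c2c(OCc3ccccc3)cc(OCc3ccccc3)c3c(=O)cc(-c4ccc(OCc5ccccc5)c(OCc5ccccc5)c4)oc23)Oc2cc(OCc3ccccc3)cc(OCc3ccccc3)c21 | intermediate
14 | (2S)-5,7-bis(benzyloxy)-2-{3,4-bis(benzyloxy)-2-[5,7-bis(benzyloxy)-2-(3,4-bis(benzyloxy)phenyl)-4-oxo-4H-chromen-8-yl]phenyl}chroman-4-one | O=C1C[C@@H](c2ccc(OCc3ccccc3)c(OCc3ccccc3)c2-c2c(OCc3ccccc3)cc(OCc3ccccc3)c3c(=O)cc(-c4ccc(OCc5ccccc5)c(OCc5ccccc5)c4)oc23)Oc2cc(OCc3ccccc3)cc(OCc3ccccc3)c21 | intermediate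
15 | (2S)-2-{2-[2-(3,4-dihydroxyphenyl)-5,7-dihydroxy-4-oxo-4H-chromen-8-yl]-3,4-dihydroxyphenyl}-5,7-dihydroxychroman-4-one | O=C1C[C@@H](c2ccc(O)c(O)c2-c2c(O)cc(O)c3c(=O)cc(-c4ccc(O)c(O)c4)oc23)Oc2cc(O)cc(O)c21 | target

Total step count: 10. Longest linear sequence: 7 (steps 1, 2, 5, 6, 8, 9, 10).

Steps most likely to fail

Step 8. The alkyne may insert with the wrong regiochemistry (branched enone), the acyl rhodium hydride may decarbonylate and deactivate the catalyst, or the oxa-Michael closure may stall at the chalcone–flavanone equilibrium. The fallback sets out from 9 and 11 and comes back at 13; it makes C3–C4 by desulfitative acyl cross-coupling instead of C–H activation. Alkyne 9 is hydroborated with catecholborane (THF, 65 °C, aqueous work-up) to the (E)-alkenylboronic acid F1. Aldehyde 11 is oxidised under Pinnick conditions (NaClO2, NaH2PO4, 2-methyl-2-butene, t-BuOH/H2O) to 4,6-bis(benzyloxy)-2-hydroxybenzoic acid F2, which is converted with EtSH, EDC and DMAP into the S-ethyl thioester F3. Liebeskind–Srogl coupling of F3 with F1 (Pd2(dba)3, tri(2-furyl)phosphine, copper thiophene-2-carboxylate Cu(O2CC4H3S), THF, 50 °C) should give chalcone 12, which is closed in the same flask with NaOAc in EtOH at reflux to 13, so both bonds of ring C are still formed in one operation.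

Step 5. The iodide may be reduced instead of borylated, and the hindered boronate may lose boron by protonolysis before the slow tetra-ortho transmetalation. The fallback sets out from 6 and 3 and comes back at 8; it is a Negishi coupling with the nucleophile on the small partner. Aldehyde 6 is masked as the 1,3-dioxolane F4 (ethylene glycol, TsOH, toluene, reflux). Bromine–lithium exchange (n-BuLi, THF, −78 °C) and ZnCl2 give the arylzinc chloride F5, which is coupled with iodide 3 (Pd2(dba)3, SPhos, THF, 65 °C) to the biaryl acetal F6. Aqueous HCl in THF then returns aldehyde 8.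

Step 9. The catalyst may discriminate the two enantiomers too weakly at the hindered, peri-substituted ketone, or the reduction may stall, so that 14 is not reached in high enantiomeric purity. The fallback sets out from 9 and 11 and comes back at 14; it replaces resolution by enantioselective closure. Step 8 is run without CsF, and after the rhodium stage chalcone 12 is cyclised in the same flask at room temperature by a quinine-derived bifunctional thiourea (or its quinidine-derived pseudoenantiomer, whichever gives 2S) under kinetic control. The sense and level of induction would have to be found by experiment. This fallback makes no compound outside the list (F0).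

Further compounds
F1 | step 8 | (E)-2-{3,4-bis(benzyloxy)-2-[5,7-bis(benzyloxy)-2-(3,4-bis(benzyloxy)phenyl)-4-oxo-4H-chromen-8-yl]phenyl}ethenylboronic acid | OB(O)/C=C/c1ccc(OCc2ccccc2)c(OCc2ccccc2)c1-c1c(OCc2ccccc2)cc(OCc2ccccc2)c2c(=O)cc(-c3ccc(OCc4ccccc4)c(OCc4ccccc4)c3)oc12
F2 | step 8 | 4,6-bis(benzyloxy)-2-hydroxybenzoic acid | O=C(O)c1c(O)cc(OCc2ccccc2)cc1OCc1ccccc1
F3 | step 8 | S-ethyl 4,6-bis(benzyloxy)-2-hydroxybenzenecarbothioate | CCSC(=O)c1c(O)cc(OCc2ccccc2)cc1OCc1ccccc1
F4 | step 5 | 2-[3,4-bis(benzyloxy)-2-bromophenyl]-1,3-dioxolane | Brc1c(C2OCCO2)ccc(OCc2ccccc2)c1OCc1ccccc1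
F5 | step 5 | [2,3-bis(benzyloxy)-6-(1,3-dioxolan-2-yl)phenyl]zinc chloride | Cl[Zn]c1c(C2OCCO2)ccc(OCc2ccccc2)c1OCc1ccccc1
F6 | step 5 | 5,7-bis(benzyloxy)-2-[3,4-bis(benzyloxy)phenyl]-8-[2,3-bis(benzyloxy)-6-(1,3-dioxolan-2-yl)phenyl]-4H-chromen-4-one | O=c1cc(-c2ccc(OCc3ccccc3)c(OCc3ccccc3)c2)oc2c(-c3c(C4OCCO4)ccc(OCc4ccccc4)c3OCc3ccccc3)c(OCc3ccccc3)cc(OCc3ccccc3)c12
F0 | step 9 | none | none
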